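Ring C is cut at O1–C8a and C4–C4a. Ring A offers two adjacent carbons, C8a (bonded to O1) and C4a (bonded to carbonyl C4). The C5 oxygen sits next to C4a and the side chain on C8 next to C8a. This is what a 3-alkoxyaryne leaves behind after an oxygen nucleophile and then an acyl group add across it. One fluoride-triggered operation joins this aryne to the enolate of a methyl α-formylarylacetate carrying C2, C3, C4 and ring B, closing the pyranone with the chain fixed at C8. The aryne precursor is a pentasubstituted ortho-silylaryl triflate whose tertiary alcohol is masked as a fluoride-inert benzyloxymethyl (BOM) acetal, so one hydrogenolysis finishes the synthesis.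

Key step: step 12

Remark: isoflavone numbering (O1, C2 to C4, C4a, C5 to C8, C8a) is also applied to ring A atoms in the open precursors. Enol 19 equilibrates with its aldehyde tautomer and is drawn as the chelated Z enol. The target has no stereocentre.

Step 1
Reactants: 1 2,4,6-trihydroxybenzaldehyde
Product: 2 2,4-bis(benzyloxy)-6-hydroxybenzaldehyde
Conditions: BnBr (2.05 equiv), K2CO3 (2.2 equiv), DMF, 0 °C to rt
Reagents that add atoms: benzyl bromide, BrCc1ccccc1
Why: Williamson etherification should stop after two alkylations because the last ortho hydroxyl is tied to the formyl oxygen by a hydrogen bond and is the least nucleophilic site.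

Step 2
Reactants: 2 2,4-bis(benzyloxy)-6-hydroxybenzaldehyde; 3 (acetonylidene)triphenylphosphorane
Product: 4 (E)-4-[2,4-bis(benzyloxy)-6-hydroxyphenyl]but-3-en-2-one
Conditions: toluene, 100 °C
Reagents that add atoms: none
Why: Wittig olefination with a stabilised ylide tolerates the free chelated phenol and should give the E enone, whose geometry is erased in step 3.

Step 3
Reactants: 4 (E)-4-[2,4-bis(benzyloxy)-6-hydroxyphenyl]but-3-en-2-one
Product: 5 4-[2,4-bis(benzyloxy)-6-hydroxyphenyl]butan-2-one
Conditions: H2 (1 atm), 10% Pd/C, 2,2'-bipyridyl (0.5 equiv), MeOH/THF, rt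
Reagents that add atoms: none
Why: Hydrogenation over nitrogen-base-poisoned Pd/C saturates the conjugated alkene while the additive suppresses hydrogenolysis of phenolic benzyl ethers, and reducing at the enone stage avoids an ionisable, electron-rich allylic tertiary alcohol.

Step 4
Reactants: 5 4-[2,4-bis(benzyloxy)-6-hydroxyphenyl]butan-2-one
Product: 6 3,5-bis(benzyloxy)-2-(3-hydroxy-3-methylbutyl)phenol
Conditions: MeMgBr (3.5 equiv), THF, 0 °C to rt; aq NH4Cl
Reagents that add atoms: methylmagnesium bromide, C[Mg]Br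
Why: In this Grignard addition the first equivalent forms the phenoxide, which opens any cyclic hemiketal, and further reagent adds to the unhindered methyl ketone to give the tertiary alcohol.

Step 5
Reactants: 6 3,5-bis(benzyloxy)-2-(3-hydroxy-3-methylbutyl)phenol
Product: 7 3,5-bis(benzyloxy)-2-(3-hydroxy-3-methylbutyl)phenyl N-isopropylcarbamate
Conditions: iPrNCO (1.3 equiv), Et3N (0.2 equiv), CH2Cl2, rt
Reagents that add atoms: isopropyl isocyanate, CC(C)N=C=O
Why: Base-catalysed carbamoylation of the phenol by the isocyanate is far faster than that of the hindered tertiary alcohol, so only the C8a oxygen should react.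

Step 6
Reactants: 7 3,5-bis(benzyloxy)-2-(3-hydroxy-3-methylbutyl)phenyl N-isopropylcarbamate
Product: 8 3,5-bis(benzyloxy)-2-[3-(benzyloxymethoxy)-3-methylbutyl]phenyl N-isopropylcarbamate
Conditions: BOMCl (3 equiv), iPr2NEt (4 equiv), nBu4NI (0.2 equiv), CH2Cl2, 40 °C
Reagents that add atoms: benzyl chloromethyl ether, ClCOCc1ccccc1
Why: Alkoxymethylation through the iodomethyl ether formed in situ is a standard mildly basic protection of tertiary alcohols, and the acetal resists fluoride and cold organolithiums yet falls in the final hydrogenolysis.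

Step 7
Reactants: 8 3,5-bis(benzyloxy)-2-[3-(benzyloxymethoxy)-3-methylbutyl]phenyl N-isopropylcarbamate
Product: 12 3,5-bis(benzyloxy)-2-[3-(benzyloxymethoxy)-3-methylbutyl]-6-(trimethylsilyl)phenyl N-isopropylcarbamate, via N-TBS carbamate 9 (not isolated), via aryllithium 10 (not isolated), via N-TBS arylsilane 11 (not isolated)
Conditions: TBSOTf (1.1 equiv), TMEDA (1.1 equiv), Et2O, 0 °C to rt; TMEDA (2 equiv), nBuLi (2.1 equiv), −78 °C; TMSCl (3.5 equiv), −78 °C to rt; aq NaHSO4
Reagents that add atoms: chlorotrimethylsilane, C[Si](C)(C)Cl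
Why: In this directed ortho-metalation of an in situ N-silylated O-aryl carbamate, C4a–H is the only site ortho to the carbamate and also adjoins the C5 benzyloxy group, so cooperative direction should place lithium there at −78 °C faster than nBuLi in Et2O removes a benzylic ether proton, and the near-stoichiometric silyl triflate is consumed by the N–H before it can activate the acetal.

Step 8
Reactants: 12 3,5-bis(benzyloxy)-2-[3-(benzyloxymethoxy)-3-methylbutyl]-6-(trimethylsilyl)phenyl N-isopropylcarbamate
Product: 14 3,5-bis(benzyloxy)-2-[3-(benzyloxymethoxy)-3-methylbutyl]-6-(trimethylsilyl)phenyl trifluoromethanesulfonate, via ortho-silylphenol 13 (not isolated)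
Conditions: DBU (1.5 equiv), Et2NH (1.2 equiv), MeCN, 40 °C; then PhNTf2 (1.5 equiv), rt
Reagents that add atoms: N-phenylbis(trifluoromethanesulfonimide), O=S(=O)(N(c1ccccc1)S(=O)(=O)C(F)(F)F)C(F)(F)F
Why: E1cB cleavage of the secondary carbamate, with Et2NH trapping the isocyanate, frees the phenoxide, and one-pot O-triflation follows under conditions that leave the aryl–silicon bond intact.

Step 9
Reactants: 15 2,4-dihydroxyphenylacetic acid
Product: 16 methyl 2,4-dihydroxyphenylacetate
Conditions: MeOH, H2SO4 (cat.), reflux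
Reagents that add atoms: methanol, CO
Why: Fischer esterification in excess methanol gives the open methyl ester and also methanolyses any benzofuranone formed from the ortho phenol.

Step 10
Reactants: 16 methyl 2,4-dihydroxyphenylacetate
Product: 17 methyl 2,4-bis(benzyloxy)phenylacetate
Conditions: BnBr (2.3 equiv), K2CO3 (3 equiv), acetone, reflux
Reagents that add atoms: benzyl bromide, BrCc1ccccc1
Why: Williamson etherification of both phenols proceeds under carbonate conditions too mild to alkylate the ester α-carbon.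

Step 11
Reactants: 17 methyl 2,4-bis(benzyloxy)phenylacetate
Product: 19 methyl (Z)-2-[2,4-bis(benzyloxy)phenyl]-3-hydroxyacrylate, via sodium enolate 18 (not isolated)
Conditions: NaH (2.5 equiv), HCO2Me (10 equiv), THF, 0 °C to rt; then 1 M HCl
Reagents that add atoms: methyl formate, COC=O
Why: Crossed Claisen condensation with the non-enolisable formate is driven by formation of the stabilised enolate, and acidification should give the enol whose Z geometry is held by a hydrogen bond to the ester carbonyl.

Step 12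
Reactants: 14 3,5-bis(benzyloxy)-2-[3-(benzyloxymethoxy)-3-methylbutyl]-6-(trimethylsilyl)phenyl trifluoromethanesulfonate; 19 methyl (Z)-2-[2,4-bis(benzyloxy)phenyl]-3-hydroxyacrylate
Product: 23 5,7-bis(benzyloxy)-3-[2,4-bis(benzyloxy)phenyl]-8-[3-(benzyloxymethoxy)-3-methylbutyl]-4H-chromen-4-one, via cesium enolate 20 (not isolated), via aryne 21 (not isolated), via aryl anion 22 (not isolated)
Conditions: 19 (1.5 equiv) pre-stirred with CsF (4 equiv), THF, rt; then 14 (1.0 equiv), 65 °C
Reagents that add atoms: none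
Why: Proposed new method: fluoride attacks the C4a silicon, triflate departs from C8a and aryne 21 is released slowly beside cesium enolate 20, whose oxygen bonds to C8a (O1–C8a) to leave aryl anion 22 with its charge at C4a. In 22 the ester carbonyl is held cis to the aryloxy group across the C2=C3 bond, so the anion closes ring C by a 6-exo-trig addition–elimination that makes C4–C4a and ejects methoxide, which picks up the enol proton parked on fluoride. The closest known reaction types are the CsF-mediated annulation of arynes with methyl salicylates to xanthones, which shows the same O-arylation and intramolecular acyl capture with a phenoxide, and the acyl-alkylation of arynes with β-keto esters, which shows the carbon attack that has to be avoided here; an enolate oxygen has not been used in this way. Orientation on the aryne is secured by the C5 benzyloxy group, whose inductive withdrawal distorts the triple bond so that the nucleophile enters at the remote terminus C8a and charge builds next to oxygen at C4a, an electronic bias expected to outweigh the steric demand of the C8 chain. Oxygen over carbon attack is secured sterically, because the enolate carbon is fully substituted, bears a twisted ortho-benzyloxyphenyl group and would have to bond to an aryne carbon flanked by the chain, whereas the terminal oxygen is open, and cesium chelation in THF keeps the U-shaped Z enolate that closure requires. No stereocentre is created, THF rather than MeCN denies the aryl anion an easy proton, and the benzyloxymethyl acetal can neither be unmasked by fluoride to an alkoxide that would trap C8a nor pass a silyl group to C4a.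

Step 13
Reactants: 23 5,7-bis(benzyloxy)-3-[2,4-bis(benzyloxy)phenyl]-8-[3-(benzyloxymethoxy)-3-methylbutyl]-4H-chromen-4-one
Product: 24 2,3-dehydrokievitone hydrate
Conditions: H2 (1 atm), 10% Pd/C, EtOAc/MeOH, rt, stopped at full conversion
Reagents that add atoms: none
Why: Catalytic hydrogenolysis cleaves the four aryl benzyl ethers and the benzylic C–O bond of the acetal, whose hemiacetal sheds formaldehyde, under neutral conditions that spare the tertiary alcohol, while the vinylogous ester bond C2=C3 is reduced much more slowly.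

Compound list
1 | 2,4,6-trihydroxybenzaldehyde | O=Cc1c(O)cc(O)cc1O | starting material
2 | 2,4-bis(benzyloxy)-6-hydroxybenzaldehyde | O=Cc1c(O)cc(OCc2ccccc2)cc1OCc1ccccc1 | intermediate
3 | (acetonylidene)triphenylphosphorane | CC(=O)C=P(c1ccccc1)(c1ccccc1)c1ccccc1 | starting material
4 | (E)-4-[2,4-bis(benzyloxy)-6-hydroxyphenyl]but-3-en-2-one | CC(=O)/C=C/c1c(O)cc(OCc2ccccc2)cc1OCc1ccccc1 | intermediate
5 | 4-[2,4-bis(benzyloxy)-6-hydroxyphenyl]butan-2-one | CC(=O)CCc1c(O)cc(OCc2ccccc2)cc1OCc1ccccc1 | intermediate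
6 | 3,5-bis(benzyloxy)-2-(3-hydroxy-3-methylbutyl)phenol | CC(C)(O)CCc1c(O)cc(OCc2ccccc2)cc1OCc1ccccc1 | intermediate
7 | 3,5-bis(benzyloxy)-2-(3-hydroxy-3-methylbutyl)phenyl N-isopropylcarbamate | CC(C)NC(=O)Oc1cc(OCc2ccccc2)cc(OCc2ccccc2)c1CCC(C)(C)O | intermediate
8 | 3,5-bis(benzyloxy)-2-[3-(benzyloxymethoxy)-3-methylbutyl]phenyl N-isopropylcarbamate | CC(C)NC(=O)Oc1cc(OCc2ccccc2)cc(OCc2ccccc2)c1CCC(C)(C)OCOCc1ccccc1 | intermediate
9 | N-(tert-butyldimethylsilyl) derivative of 8 (not isolated) | CC(C)N([Si](C)(C)C(C)(C)C)C(=O)Oc1cc(OCc2ccccc2)cc(OCc2ccccc2)c1CCC(C)(C)OCOCc1ccccc1 | intermediate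
10 | C4a-lithiated 9 (not isolated) | CC(C)N([Si](C)(C)C(C)(C)C)C(=O)Oc1c([Li])c(OCc2ccccc2)cc(OCc2ccccc2)c1CCC(C)(C)OCOCc1ccccc1 | intermediate
11 | C4a-trimethylsilylated 9 (not isolated) | CC(C)N([Si](C)(C)C(C)(C)C)C(=O)Oc1c([Si](C)(C)C)c(OCc2ccccc2)cc(OCc2ccccc2)c1CCC(C)(C)OCOCc1ccccc1 | intermediate
12 | 3,5-bis(benzyloxy)-2-[3-(benzyloxymethoxy)-3-methylbutyl]-6-(trimethylsilyl)phenyl N-isopropylcarbamate | CC(C)NC(=O)Oc1c([Si](C)(C)C)c(OCc2ccccc2)cc(OCc2ccccc2)c1CCC(C)(C)OCOCc1ccccc1 | intermediate
13 | 3,5-bis(benzyloxy)-2-[3-(benzyloxymethoxy)-3-methylbutyl]-6-(trimethylsilyl)phenol (not isolated) | Oc1c([Si](C)(C)C)c(OCc2ccccc2)cc(OCc2ccccc2)c1CCC(C)(C)OCOCc1ccccc1 | intermediate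
14 | 3,5-bis(benzyloxy)-2-[3-(benzyloxymethoxy)-3-methylbutyl]-6-(trimethylsilyl)phenyl trifluoromethanesulfonate | CC(C)(OCOCc1ccccc1)CCc1c(OCc2ccccc2)cc(OCc2ccccc2)c([Si](C)(C)C)c1OS(=O)(=O)C(F)(F)F | intermediate
15 | 2,4-dihydroxyphenylacetic acid | OC(=O)Cc1ccc(O)cc1O | starting material
16 | methyl 2,4-dihydroxyphenylacetate | COC(=O)Cc1ccc(O)cc1O | intermediate
17 | methyl 2,4-bis(benzyloxy)phenylacetate | COC(=O)Cc1ccc(OCc2ccccc2)cc1OCc1ccccc1 | intermediate
18 | sodium (Z)-enolate of 19 (not isolated) | [Na+].[O-]/C=C(\C(=O)OC)c1ccc(OCc2ccccc2)cc1OCc1ccccc1 | intermediate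
19 | methyl (Z)-2-[2,4-bis(benzyloxy)phenyl]-3-hydroxyacrylate | O/C=C(\C(=O)OC)c1ccc(OCc2ccccc2)cc1OCc1ccccc1 | intermediate
20 | cesium (Z)-enolate of 19 (not isolated) | [Cs+].[O-]/C=C(\C(=O)OC)c1ccc(OCc2ccccc2)cc1OCc1ccccc1 | intermediate
21 | 3,5-bis(benzyloxy)-6-[3-(benzyloxymethoxy)-3-methylbutyl]-1,2-didehydrobenzene, aryne C4a≡C8a (not isolated) | CC(C)(OCOCc1ccccc1)CCC1=C(OCc2ccccc2)C=C(OCc2ccccc2)C#C1 | intermediate
22 | cesium salt of the C4a aryl anion of the (Z)-O-aryl enol ether (not isolated) | CC(C)(OCOCc1ccccc1)CCc1c(OCc2ccccc2)cc(OCc2ccccc2)[c-]c1O/C=C(\C(=O)OC)c1ccc(OCc2ccccc2)cc1OCc1ccccc1.[Cs+] | intermediate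
23 | 5,7-bis(benzyloxy)-3-[2,4-bis(benzyloxy)phenyl]-8-[3-(benzyloxymethoxy)-3-methylbutyl]-4H-chromen-4-one | CC(C)(OCOCc1ccccc1)CCc1c(OCc2ccccc2)cc(OCc2ccccc2)c2c(=O)c(-c3ccc(OCc4ccccc4)cc3OCc3ccccc3)coc12 | intermediate
24 | 2,3-dehydrokievitone hydrate, 3-(2,4-dihydroxyphenyl)-5,7-dihydroxy-8-(3-hydroxy-3-methylbutyl)-4H-chromen-4-one | CC(C)(O)CCc1c(O)cc(O)c2c(=O)c(-c3ccc(O)cc3O)coc12 | target

Total step count: 13. Longest linear sequence: 10 (steps 1 to 8, 12 and 13). Steps 9 to 11 form the convergent ring B branch.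

Steps most likely to fail

**Step 12**
- The ambident enolate may attack through carbon, with capture of the formyl group and C–C fragmentation.
- Addition may occur at the C4a terminus of the aryne.
- The aryl anion may be protonated before acyl capture.
- The side-chain acetal oxygen may intercept the aryne.

The fallback uses known chemistry only, sets out from 8 and returns at 23. Compound 8 is N-silylated and lithiated as in step 7. Aryllithium 10 is quenched with N-methoxy-N-methylacetamide to give N-TBS ortho-acetyl carbamate F1, which loses its N-silyl group on acidic work-up to give ortho-acetyl carbamate F2. DBU/Et2NH in MeCN at 40 °C frees 2-hydroxyacetophenone F3. Heating with DMF dimethyl acetal gives enaminone F4. I2 in CHCl3 causes iodocyclisation with loss of dimethylamine to 3-iodochromone F5. Ring B comes from 4-bromoresorcinol, which is benzylated (BnBr, K2CO3) to aryl bromide F6 and converted by bromine–lithium exchange and B(OiPr)3 into boronic acid F7. Suzuki–Miyaura coupling of F5 and F7 (Pd(PPh3)4, Na2CO3, DME/H2O, 80 °C) should deliver 23.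

**Step 7**
- Deprotonation may compete at a benzylic ether position or at C6 between the two benzyloxy groups.
- The silyl triflate may activate the acetal.
- The carbamoyl group may shift to carbon on warming.

The fallback sets out from 6, returns at 14 and replaces steps 5 to 8 by halogen–metal exchange. Phenol 6 is brominated at its only free ortho position with NBS and catalytic iPr2NH in CH2Cl2 at low temperature, giving bromophenol F8. TMSCl/imidazole silylates both hydroxyl groups to bis(trimethylsilyl) ether F9. nBuLi in THF at −78 °C effects bromine–lithium exchange and the retro-Brook oxygen-to-carbon silyl shift to lithium phenoxide F10. PhNTf2 converts F10 in the same flask into O-silylated silyl triflate F11. Citric acid in MeOH removes the tertiary O-silyl group to give hydroxy silyl triflate F12. BOMCl/iPr2NEt as in step 6 then gives 14.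

**Step 13**
- Cleavage of the tertiary acetal may stall.
- The C2=C3 bond may be saturated on prolonged exposure.
- The nucleophilic ring A may capture the released formaldehyde.

The fallback sets out from 23 and returns at 24. The acetal is removed first by acid-catalysed exchange with methanol (HCl from AcCl, MeOH/THF, rt). Every phenol is still benzylated at that point, so the C7 oxygen cannot close a chroman onto the tertiary centre. This gives tetra-O-benzyl alcohol F13. Its four aryl benzyl ethers then fall in a short hydrogenolysis (H2, Pd/C, EtOAc/MeOH) with no formaldehyde present.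

Further compounds
F1 | step 12 | 2-acetyl-3,5-bis(benzyloxy)-6-[3-(benzyloxymethoxy)-3-methylbutyl]phenyl N-(tert-butyldimethylsilyl)-N-isopropylcarbamate | CC(C)N([Si](C)(C)C(C)(C)C)C(=O)Oc1c(C(C)=O)c(OCc2ccccc2)cc(OCc2ccccc2)c1CCC(C)(C)OCOCc1ccccc1
F2 | step 12 | 2-acetyl-3,5-bis(benzyloxy)-6-[3-(benzyloxymethoxy)-3-methylbutyl]phenyl N-isopropylcarbamate | CC(C)NC(=O)Oc1c(C(C)=O)c(OCc2ccccc2)cc(OCc2ccccc2)c1CCC(C)(C)OCOCc1ccccc1
F3 | step 12 | 1-{4,6-bis(benzyloxy)-3-[3-(benzyloxymethoxy)-3-methylbutyl]-2-hydroxyphenyl}ethan-1-one | CC(=O)c1c(O)c(CCC(C)(C)OCOCc2ccccc2)c(OCc2ccccc2)cc1OCc1ccccc1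
F4 | step 12 | (E)-1-{4,6-bis(benzyloxy)-3-[3-(benzyloxymethoxy)-3-methylbutyl]-2-hydroxyphenyl}-3-(dimethylamino)prop-2-en-1-one | CN(C)/C=C/C(=O)c1c(O)c(CCC(C)(C)OCOCc2ccccc2)c(OCc2ccccc2)cc1OCc1ccccc1
F5 | step 12 | 5,7-bis(benzyloxy)-8-[3-(benzyloxymethoxy)-3-methylbutyl]-3-iodo-4H-chromen-4-one | CC(C)(OCOCc1ccccc1)CCc1c(OCc2ccccc2)cc(OCc2ccccc2)c2c(=O)c(I)coc12
F6 | step 12 | 2,4-bis(benzyloxy)-1-bromobenzene | Brc1ccc(OCc2ccccc2)cc1OCc1ccccc1
F7 | step 12 | 2,4-bis(benzyloxy)phenylboronic acid | OB(O)c1ccc(OCc2ccccc2)cc1OCc1ccccc1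
F8 | step 7 | 3,5-bis(benzyloxy)-2-bromo-6-(3-hydroxy-3-methylbutyl)phenol | CC(C)(O)CCc1c(O)c(Br)c(OCc2ccccc2)cc1OCc1ccccc1
F9 | step 7 | bis(trimethylsilyl) ether of F8 | CC(C)(O[Si](C)(C)C)CCc1c(O[Si](C)(C)C)c(Br)c(OCc2ccccc2)cc1OCc1ccccc1
F10 | step 7 | lithium 3,5-bis(benzyloxy)-2-[3-methyl-3-(trimethylsilyloxy)butyl]-6-(trimethylsilyl)phenoxide | [Li+].[O-]c1c([Si](C)(C)C)c(OCc2ccccc2)cc(OCc2ccccc2)c1CCC(C)(C)O[Si](C)(C)C
F11 | step 7 | 3,5-bis(benzyloxy)-2-[3-methyl-3-(trimethylsilyloxy)butyl]-6-(trimethylsilyl)phenyl trifluoromethanesulfonate | CC(C)(O[Si](C)(C)C)CCc1c(OCc2ccccc2)cc(OCc2ccccc2)c([Si](C)(C)C)c1OS(=O)(=O)C(F)(F)F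
F12 | step 7 | 3,5-bis(benzyloxy)-2-(3-hydroxy-3-methylbutyl)-6-(trimethylsilyl)phenyl trifluoromethanesulfonate | CC(C)(O)CCc1c(OCc2ccccc2)cc(OCc2ccccc2)c([Si](C)(C)C)c1OS(=O)(=O)C(F)(F)F
F13 | step 13 | 5,7-bis(benzyloxy)-3-[2,4-bis(benzyloxy)phenyl]-8-(3-hydroxy-3-methylbutyl)-4H-chromen-4-one | CC(C)(O)CCc1c(OCc2ccccc2)cc(OCc2ccccc2)c2c(=O)c(-c3ccc(OCc4ccccc4)cc3OCc3ccccc3)coc12
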